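## Retrosynthetic overview

1. Ambrein ⇒ (remove O‑TES) ⇒ sp3–sp2 Suzuki disconnection at the CH2–CH= bond: C14 (E)-vinyl iodide **10** + C16 bicyclic iodide **22**.
2. **10** ⇒ alkyne **9** (Zr-catalysed carboalumination sets the E-trisubstituted alkene) ⇒ (S)-2-allyl-3,3-dimethylcyclohexanone **5** (Pd decarboxylative asymmetric allylation); this six-membered ring is bought intact as 3-methylcyclohexenone.
3. **22** ⇒ ambradiol **19** ⇒ (+)-sclareolide **18** ⇒ (−)-Ambrox **17** ⇒ (3E,7E)-homofarnesol **16**.
4. **16** ⇒ two rounds of acetylide alkylation and carboalumination/ethylene oxide opening from 5-bromo-2-methylpent-2-ene.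
5. Ring order: decalin ring A, then ring B, then a temporary tetrahydrofuran, all in one enantioselective cationic cascade (step 14); the THF is later oxidised and reductively opened.

Assumption 1: the (R,R) antipode of the Trost ligand is taken to give (S)-**5**; if the sense is opposite, the (S,S) ligand is used and nothing else changes.
Assumption 2: an engineered squalene–hopene cyclase whole-cell catalyst is available for step 14.

## Left-hand fragment (steps 1–8)

**Step 1**
Reactants: **1**, 3-methylcyclohex-2-en-1-one
Product: **2**, [(3,3-dimethylcyclohex-1-en-1-yl)oxy]trimethylsilane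
Conditions: Me2CuLi, Et2O, 0 °C; then TMSCl, Et3N, 0 °C → rt
Reagents that add atoms: lithium dimethylcuprate, [Li+].C[Cu-]C; chlorotrimethylsilane, C[Si](C)(C)Cl
Why: Cuprate conjugate addition to the β-methyl enone builds the gem-dimethyl carbon, and O-silylation of the resulting enolate fixes the enol double bond toward the quaternary carbon (no stereocentre).

**Step 2**
Reactants: **2**; **3**, allyl chloroformate
Product: **4**, allyl 3,3-dimethylcyclohex-1-en-1-yl carbonate
Conditions: MeLi, THF, 0 °C → rt; TMEDA; then **3**, −78 °C
Reagents that add atoms: allyl chloroformate (**3**), C=CCOC(=O)Cl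
Why: MeLi cleaves the silyl enol ether to the regiodefined lithium enolate, which the hard chloroformate acylates on oxygen to give the enol carbonate.

**Step 3**
Reactants: **4**
Product: **5**, (2S)-3,3-dimethyl-2-(prop-2-en-1-yl)cyclohexan-1-one
Conditions: Pd2(dba)3·CHCl3 (2.5 mol%), (R,R)-ANDEN-phenyl Trost ligand (5.5 mol%), 1,4-dioxane, rt (−CO2)
Reagents that add atoms: none
Why: Decarboxylative asymmetric allylic alkylation (Tsuji–Trost, enol carbonate variant): the ligand-bound π-allyl-Pd/enolate ion pair recombines only at C2 and on one enolate face, setting the (S) centre under neutral, non-equilibrating conditions.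

**Step 4**
Reactants: **5**
Product: **6**, (2S)-1,1-dimethyl-3-methylidene-2-(prop-2-en-1-yl)cyclohexane
Conditions: Zn, CH2Br2, TiCl4, THF/CH2Cl2, 0 °C → rt
Reagents that add atoms: dibromomethane, BrCBr
Why: Takai–Lombardo methylenation is non-basic, so the hindered enolisable ketone becomes the exocyclic alkene without epimerising the α-stereocentre, which is configurationally safe from here on.

**Step 5**
Reactants: **6**
Product: **7**, 3-[(1S)-2,2-dimethyl-6-methylidenecyclohexyl]propan-1-ol
Conditions: Sia2BH (1.3 equiv), THF, 0 °C; then NaOH, H2O2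
Reagents that add atoms: hydrogen peroxide, OO
Why: Anti-Markovnikov hydroboration–oxidation; bulky disiamylborane takes the monosubstituted allyl alkene far faster than the hindered 1,1-disubstituted exocyclic alkene.

**Step 6**
Reactants: **7**
Product: **8**, 3-[(1S)-2,2-dimethyl-6-methylidenecyclohexyl]propanal
Conditions: Dess–Martin periodinane, NaHCO3, CH2Cl2, 0 °C → rt
Reagents that add atoms: none
Why: Buffered Dess–Martin oxidation stops at the aldehyde and leaves the alkene and the remote stereocentre untouched.

**Step 7**
Reactants: **8**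
Product: **9**, (2S)-2-(but-3-yn-1-yl)-1,1-dimethyl-3-methylidenecyclohexane
Conditions: dimethyl (1-diazo-2-oxopropyl)phosphonate, K2CO3, MeOH, 0 °C → rt
Reagents that add atoms: Ohira–Bestmann reagent, CC(=O)C(=[N+]=[N-])P(=O)(OC)OC
Why: Seyferth–Gilbert homologation (Ohira–Bestmann modification) converts the aldehyde to the terminal alkyne with one added carbon under mild base; the stereocentre is γ to the aldehyde and cannot epimerise.

**Step 8**
Reactants: **9**
Product: **10**, (2S)-2-[(3E)-4-iodo-3-methylbut-3-en-1-yl]-1,1-dimethyl-3-methylidenecyclohexane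
Conditions: Me3Al, Cp2ZrCl2 (0.25 equiv), CH2Cl2, 0 °C → rt; then I2, THF, −30 → 0 °C
Reagents that add atoms: trimethylaluminium, C[Al](C)C; iodine, II
Why: Negishi Zr-catalysed carboalumination adds Me–Al syn across the terminal alkyne (Me to the internal carbon) and iodinolysis with retention gives the (E)-vinyl iodide; the 1,1-disubstituted alkene is inert to the achiral zirconocene.

## Right-hand fragment (steps 9–19)

**Step 9**
Reactants: **11**, 5-bromo-2-methylpent-2-ene
Product: **12**, 6-methylhept-5-en-1-yne
Conditions: lithium acetylide–ethylenediamine complex, DMSO, 10 °C → rt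
Reagents that add atoms: lithium acetylide, [Li]C#C
Why: SN2 alkylation of the acetylide by the primary bromide in a dipolar aprotic solvent.

**Step 10**
Reactants: **12**
Product: **13**, (3E)-4,8-dimethylnona-3,7-dien-1-ol (homogeraniol)
Conditions: Me3Al, Cp2ZrCl2 (cat.), CH2Cl2, rt; evaporate; n-BuLi, hexane/THF, −78 → 0 °C; ethylene oxide, 0 °C → rt
Reagents that add atoms: trimethylaluminium, C[Al](C)C; ethylene oxide, C1CO1
Why: Syn carboalumination gives the (E)-alkenylalane, whose ate complex opens ethylene oxide with retention of alkene geometry, setting the first E-trisubstituted alkene.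

**Step 11**
Reactants: **13**
Product: **14**, (6E)-9-bromo-2,6-dimethylnona-2,6-diene
Conditions: CBr4, PPh3, CH2Cl2, 0 °C
Reagents that add atoms: carbon tetrabromide, BrC(Br)(Br)Br
Why: Appel bromination is an SN2 displacement at the primary homoallylic carbon, so no allylic cation forms and the alkene is not scrambled.

**Step 12**
Reactants: **14**
Product: **15**, (5E)-6,10-dimethylundeca-5,9-dien-1-yne
Conditions: lithium acetylide–ethylenediamine complex, DMSO, 10 °C → rt
Reagents that add atoms: lithium acetylide, [Li]C#C
Why: SN2 alkylation of the acetylide, the same reaction as step 9.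

**Step 13**
Reactants: **15**
Product: **16**, (3E,7E)-4,8,12-trimethyltrideca-3,7,11-trien-1-ol (homofarnesol)
Conditions: Me3Al, Cp2ZrCl2 (cat.), CH2Cl2, rt; evaporate; n-BuLi, hexane/THF, −78 → 0 °C; ethylene oxide, 0 °C → rt
Reagents that add atoms: trimethylaluminium, C[Al](C)C; ethylene oxide, C1CO1
Why: Second Negishi carboalumination and epoxide opening sets the second E-trisubstituted alkene; the existing trisubstituted alkenes are inert.

**Step 14**
Reactants: **16**
Product: **17**, (−)-Ambrox, (3aR,5aS,9aS,9bR)-3a,6,6,9a-tetramethyldodecahydronaphtho[2,1-b]furan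
Conditions: engineered squalene–hopene cyclase (A. acidocaldarius SHC variant, recombinant E. coli whole cells), citrate buffer pH 6, SDS, 35 °C; recrystallise from hexane
Reagents that add atoms: none
Why: Enzyme-templated proton-initiated chair–chair polyene cyclisation: the E,E geometry gives anti addition across both alkenes (trans-decalin) and the hydroxyl traps the tertiary cation equatorially, setting all four stereocentres in the natural absolute sense.

**Step 15**
Reactants: **17**
Product: **18**, (+)-sclareolide, (3aR,5aS,9aS,9bR)-3a,6,6,9a-tetramethyldecahydronaphtho[2,1-b]furan-2(1H)-one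
Conditions: RuCl3·xH2O (5 mol%), NaIO4, CCl4/MeCN/H2O, rt
Reagents that add atoms: sodium periodate (oxygen source via RuO4), [Na+].[O-]I(=O)(=O)=O
Why: RuO4 ether-to-lactone oxidation attacks the only O–CH2 group; no stereocentre is involved.

**Step 16**
Reactants: **18**
Product: **19**, ambradiol, (1R,2R,4aS,8aS)-1-(2-hydroxyethyl)-2,5,5,8a-tetramethyldecahydronaphthalen-2-ol
Conditions: LiAlH4, THF, 0 °C → rt
Reagents that add atoms: none
Why: Hydride reduction of the lactone cleaves only the acyl C–O bond, so the tertiary carbinol keeps its configuration.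

**Step 17**
Reactants: **19**
Product: **20**, bis(triethylsilyl) ether of **19**
Conditions: TESOTf (3 equiv), 2,6-lutidine, CH2Cl2, −78 → 0 °C
Reagents that add atoms: triethylsilyl triflate, CC[Si](CC)(CC)OS(=O)(=O)C(F)(F)F
Why: The silyl triflate silylates both hydroxyls, including the hindered tertiary one, which would otherwise displace any leaving group on the side chain to re-form the tetrahydrofuran.

**Step 18**
Reactants: **20**
Product: **21**, 2-[(1R,2R,4aS,8aS)-2,5,5,8a-tetramethyl-2-(triethylsilyloxy)decahydronaphthalen-1-yl]ethan-1-ol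
Conditions: PPTS (cat.), MeOH/CH2Cl2, 0 °C
Reagents that add atoms: none
Why: Acid-catalysed methanolysis removes the unhindered primary TES ether much faster than the hindered tertiary one.

**Step 19**
Reactants: **21**
Product: **22**, triethyl{[(1R,2R,4aS,8aS)-1-(2-iodoethyl)-2,5,5,8a-tetramethyldecahydronaphthalen-2-yl]oxy}silane
Conditions: I2, PPh3, imidazole, CH2Cl2, 0 °C → rt
Reagents that add atoms: iodine, II
Why: Appel-type (Garegg–Samuelsson) iodination is an SN2 displacement at the primary carbon, and the silyl-capped tertiary oxygen cannot cyclise.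

## Fragment union and completion (steps 20–21)

**Step 20**
Reactants: **22**; **10**
Product: **23**, ambrein triethylsilyl ether
Conditions: **22**, t-BuLi (2.1 equiv), Et2O, −78 °C; B-MeO-9-BBN, THF, −78 °C → rt; then **10**, Pd(dppf)Cl2·CH2Cl2 (5 mol%), AsPh3, aq. K3PO4, DMF, rt
Reagents that add atoms: none (both partners are numbered reactants; boron is not retained)
Why: B-alkyl Suzuki–Miyaura coupling (Marshall–Johnson protocol): iodine–lithium exchange and borinate formation give a primary alkylborane that couples with the vinyl iodide with retention of E geometry, joining the C16 and C14 halves.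

**Step 21**
Reactants: **23**
Product: **24**, (+)-ambrein
Conditions: TBAF, THF, 40 °C
Reagents that add atoms: none
Why: Fluoride desilylation frees the tertiary alcohol under non-acidic conditions, so the alcohol does not dehydrate and the exocyclic alkene does not isomerise.

## Compound list

1 | 3-methylcyclohex-2-en-1-one | CC1=CC(=O)CCC1 | starting material
2 | [(3,3-dimethylcyclohex-1-en-1-yl)oxy]trimethylsilane | C[Si](C)(C)OC1=CC(C)(C)CCC1 | intermediate
3 | allyl chloroformate | C=CCOC(=O)Cl | starting material
4 | allyl 3,3-dimethylcyclohex-1-en-1-yl carbonate | C=CCOC(=O)OC1=CC(C)(C)CCC1 | intermediate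
5 | (2S)-3,3-dimethyl-2-(prop-2-en-1-yl)cyclohexan-1-one | O=C1CCCC(C)(C)[C@@H]1CC=C | intermediate
6 | (2S)-1,1-dimethyl-3-methylidene-2-(prop-2-en-1-yl)cyclohexane | C=C1CCCC(C)(C)[C@@H]1CC=C | intermediate
7 | 3-[(1S)-2,2-dimethyl-6-methylidenecyclohexyl]propan-1-ol | C=C1CCCC(C)(C)[C@@H]1CCCO | intermediate
8 | 3-[(1S)-2,2-dimethyl-6-methylidenecyclohexyl]propanal | C=C1CCCC(C)(C)[C@@H]1CCC=O | intermediate
9 | (2S)-2-(but-3-yn-1-yl)-1,1-dimethyl-3-methylidenecyclohexane | C=C1CCCC(C)(C)[C@@H]1CCC#C | intermediate
10 | (2S)-2-[(3E)-4-iodo-3-methylbut-3-en-1-yl]-1,1-dimethyl-3-methylidenecyclohexane | C=C1CCCC(C)(C)[C@@H]1CC/C(C)=C/I | intermediate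
11 | 5-bromo-2-methylpent-2-ene | CC(C)=CCCBr | starting material
12 | 6-methylhept-5-en-1-yne | CC(C)=CCCC#C | intermediate
13 | (3E)-4,8-dimethylnona-3,7-dien-1-ol | CC(C)=CCC/C(C)=C/CCO | intermediate
14 | (6E)-9-bromo-2,6-dimethylnona-2,6-diene | CC(C)=CCC/C(C)=C/CCBr | intermediate
15 | (5E)-6,10-dimethylundeca-5,9-dien-1-yne | CC(C)=CCC/C(C)=C/CCC#C | intermediate
16 | (3E,7E)-4,8,12-trimethyltrideca-3,7,11-trien-1-ol | CC(C)=CCC/C(C)=C/CC/C(C)=C/CCO | intermediate
17 | (−)-Ambrox, (3aR,5aS,9aS,9bR) | C1C[C@@H]2[C@@]3(C)CCCC(C)(C)[C@@H]3CC[C@@]2(C)O1 | intermediate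
18 | (+)-sclareolide, (3aR,5aS,9aS,9bR) | O=C1C[C@@H]2[C@@]3(C)CCCC(C)(C)[C@@H]3CC[C@@]2(C)O1 | intermediate
19 | ambradiol, (1R,2R,4aS,8aS) | OCC[C@@H]1[C@@]2(C)CCCC(C)(C)[C@@H]2CC[C@@]1(C)O | intermediate
20 | ambradiol bis(triethylsilyl) ether | CC[Si](CC)(CC)OCC[C@@H]1[C@@]2(C)CCCC(C)(C)[C@@H]2CC[C@@]1(C)O[Si](CC)(CC)CC | intermediate
21 | ambradiol tertiary mono-TES ether (primary alcohol free) | OCC[C@@H]1[C@@]2(C)CCCC(C)(C)[C@@H]2CC[C@@]1(C)O[Si](CC)(CC)CC | intermediate
22 | primary iodide of 21 | ICC[C@@H]1[C@@]2(C)CCCC(C)(C)[C@@H]2CC[C@@]1(C)O[Si](CC)(CC)CC | intermediate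
23 | ambrein triethylsilyl ether | C=C1CCCC(C)(C)[C@@H]1CC/C(C)=C/CC[C@@H]1[C@@]2(C)CCCC(C)(C)[C@@H]2CC[C@@]1(C)O[Si](CC)(CC)CC | intermediate
24 | (+)-ambrein | C=C1CCCC(C)(C)[C@@H]1CC/C(C)=C/CC[C@@H]1[C@@]2(C)CCCC(C)(C)[C@@H]2CC[C@@]1(C)O | target

## Totals and risks

Total step count: 21.
Longest linear sequence: 13 steps (steps 9–21, from **11** to **24**); the other branch is 8 steps (1–8) before the union.

Steps most likely to fail:

1. **Step 3** (asymmetric allylation forming a tertiary α-centre beside a quaternary carbon; rate, ee and facial sense are uncertain). Fallback: Johnson–Claisen rearrangement of (3,3-dimethylcyclohex-1-en-1-yl)methanol with triethyl orthoacetate gives racemic 2-(2,2-dimethyl-6-methylidenecyclohexyl)acetate. Saponify, resolve the acid as its 1-phenylethylammonium salt, then LiAlH4, Appel iodination and acetylide alkylation lead to **9**. This replaces asymmetric catalysis with a classical resolution.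

2. **Step 14** (depends on an active cyclase variant and on substrate loading). Fallback: chemical asymmetric polyene cyclisation of **16** with a confined chiral Brønsted acid (imidodiphosphorimidate type) in a fluorinated alcohol, then recrystallisation of **17** to enantiopurity. If that also fails, oxidise **16** to homofarnesylic acid, cyclise with ClSO3H to racemic **18** and resolve at the diol stage.

3. **Step 20** (alkyllithium generation next to a silyl ether, β-hydride elimination, trisubstituted vinyl iodide). Fallback: reverse the polarity. Lithiate **10** (t-BuLi, −78 °C), convert it to the alkenyl cuprate or alkenylmagnesium/Li2CuCl4 species, and alkylate iodide **22** by SN2, avoiding both palladium and an organometallic on the decalin fragment.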